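(Readings and results are simulated for substances that don't exist; the scatter is artificial.)

- In the amber run the side product still climbs after target has formed, and its gap to the last reading shrinks from 2.1 percentage points to 0.6 points between 0.667 min and 1.33 min; I read that as starting material decaying by itself with a half-life of about 0.367 min, rough since the second gap is close to the scatter.

| flask | starting material | partner | remark | time |
|---|---|---|---|---|
| blue | 2 mM | 0.95 equiv | run made earlier |  |
| grey | 1.3 mM | 0.95 equiv | run made earlier |  |
| amber | 3 mM | 0.95 equiv | run made earlier |  |
| noon | 2.0 mM (fed, over 3.0 min) | 0.950 equiv | all else is in the flask from the start; the feed brings no volume worth counting | 4.0 min |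
| winter | 2.0 mM | 0.950 equiv (in portions, 2, over 3.0 min) | first portion at the start, last at 3.0 min | 4.0 min |
| spring | 2.0 mM | 0.950 equiv (fed, over 3.0 min) | all else is in the flask from the start; the feed brings no volume worth counting | 4.0 min |
| autumn | 2.0 mM | 0.950 equiv | everything together at the start | 4.0 min |

- blue (time / min: target / %, side product / %): 0.200: 63.7, 6.6; 0.667: 56.9, 10.7; 1.00: 55.8, 11.1; 1.50: 57.2, 11.1; 2.50: 56.7, 12.6
- grey (time / min: target / %, side product / %): 1.00: 56.0, 13.2; 2.00: 55.5, 14.6; 3.00: 57.3, 14.6; 4.00: 55.4, 14.4; 5.00: 56.0, 15.6
- amber (time / min: target / %, side product / %): 0.417: 59.1, 7.8; 0.667: 58.3, 10.3; 1.33: 56.9, 11.8; 2.50: 57.8, 12.2; 5.00: 57.9, 12.4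

(readings scatter by 0.5 percentage points)

* the flask that comes out highest in share of target in target plus side product, or "all alike" when all lie within 1.5 percentage points (noon / winter / spring / autumn / all alike)
* share of target in target plus side product at the end, noon
* share of target in target plus side product at the end, winter
* share of target in target plus side product at the end, spring
* share of target in target plus side product at the end, autumn



- What matters is the catch: the part of the charge that meets partner before it decays. Partner, the limiting reagent by the charge, caps it at its equivalents.
- Blue's last reading gives 0.649 as the keep, the part of caught starting material that stands as target at the end, assuming that what the readings miss left by way of target. With uncaught starting material ending as side product, the share is then keep × catch / (keep × catch + 1 − catch).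
- One extreme is autumn, which has blue's charges, and blue's last reading gives 81.8%. The other is partner arriving too late, with catch zero and share zero.
- Spring lies between, since the half-life I read for starting material is shorter than the feed. If each drop of partner is caught at once, catch = ln(1 + x)/x, with x = decay constant × feed time / equivalents = 5.97. That gives a catch of 0.325 and a share of 23.8%.
- By my half-life, decay with no partner present leaves about 0.345% of the charge when winter's last portion arrives, so I take winter's catch as the first portion, and its share as 37.0%.
- For noon, where partner stands waiting for the fed starting material, I commit to no number.
- The forecast picks autumn, with 78.5% (70% to 86%) for noon, 81% (76% to 86%) for winter, 79.5% (71% to 88%) for spring and 82.5% (81% to 84%) for autumn: “Feeding either reagent keeps its concentration low, so I expect slightly poorer shares”. My winter and spring lie far below it.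
- The flasks give 20.8% for noon, 36.5% for winter, 26.2% for spring and 81.5% for autumn, so autumn comes highest. Noon ends holding 0.680 mM of self-condensation product, with partner at 0%. Its side product 67.3% and starting material 5.71% leave a catch of 27.0%, which the keep turns into 17.5% target; the flask holds 17.7%.

    starting material + partner → target (k = 490 M⁻¹ s⁻¹)
    starting material → side product (k = 0.0230 s⁻¹)
    target ⇌ isomer of the product (K = 0.530, k = 0.0400 s⁻¹)
    2 partner → self-condensation product (k = 27.0 M⁻¹ s⁻¹)

- Autumn with partner cut to 0.570 equiv has its catch capped there, so the keep gives a share of about 46.2% and side product of about 43.0%. That neighbour gives 44.3%, with side product 45.0%.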